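(The readings were computed on assumed constants, and the scatter is random.)

Start from X.

all flasks: X 0.10 M

| flask | Z | remark | time |
|---|---|---|---|
| Sunday's | 0.052 M | run made earlier |  |
| Wednesday's | 0.30 M | run made earlier |  |
| zeta | 0.0800 M |  | 30 h |
| alpha | 0.200 M |  | 30 h |
| theta | 0.400 M |  | 30 h |

| run | time / h | J / % | X / % |
|---|---|---|---|
| Sunday's | 1.33 | 4 | 100 |
| Sunday's | 4.00 | 3 | 98 |
| Sunday's | 8.00 | 7 | 91 |
| Sunday's | 10.0 | 9 | 93 |
| Sunday's | 15.0 | 10 | 87 |
| Wednesday's | 3.00 | 16 | 86 |
| Wednesday's | 6.00 | 22 | 73 |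
| Wednesday's | 10.0 | 24 | 59 |
| Wednesday's | 12.0 | 26 | 53 |
| Wednesday's | 15.0 | 28 | 45 |

(each reading ± 1.5 percentage points)



1. J at the end, in percent of the X charged, for each flask in turn (zeta, alpha, theta)

At the bench, a flask with Z in excess is pseudo-first-order: X loses equal powers of ten in equal times. So I count in decades. Wednesday's run falls to 45% of its X at 15.0 h, which gives 0.0771 M⁻¹ h⁻¹: the decades of X lost per hour and per molar of Z charged, my decade constant. Sunday's run, from its own small loss, reads 0.0775 M⁻¹ h⁻¹, so as far as these readings show, the loss goes with Z to the first power.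

With Z held at its charge, 30 h takes zeta 0.185 decades down, alpha 0.462 and theta 0.925, leaving fractions of 0.653, 0.345 and 0.119 of X.

The rule wants Z at 10 to one over X, but the charges stand at 0.800, 2.00 and 4.00. In zeta, the X lost would cost 43.3% of Z's charge at one Z each, so there the rule is past its border and I expect more X left than it says.

For J, Wednesday's run ends 0.347 decades down with J at 28% and levelling. Alpha lies nearest that depth, so I expect the most J there. Sunday's run shows 10% of J at 87% of X, less than Wednesday's 16% at 86%, so with its low Z I put zeta under the 22% that Wednesday's run reads at 73% of X.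

The forecast, holding that “J must react onward, consuming a second Z”, gives 23%, 29% and 15%; its zeta stands above the 22% I took as my ceiling.

The flasks give J of 17.4%, 25.4% and 23.3%.

    X + Z ⇌ G + J (K = 35.0, k = 0.190 M⁻¹ h⁻¹)
    J + Z ⇌ G + L (K = 0.570, k = 0.370 M⁻¹ h⁻¹)
    G → Q (k = 0.0800 h⁻¹)
    X + J → D (k = 0.160 M⁻¹ h⁻¹)

In alpha, the forward step from J to L alone has J's half-life at 9.4 h with the other concentrations as charged, shorter than the 43 h of X + J to D. At the end, alpha's X stands at 38.2%, which is 0.418 decades, less than my 0.462. At the end, zeta's X stands at 67.0%, which is 0.174 decades against my 0.185.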